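The added ligand separates our flask from the eta run: 7.7 mM against 12 mM, with the other charges equal.

| flask | starting material | partner | catalyst | added ligand | remark | time |
|---|---|---|---|---|---|---|
| eta | 2 M | 1 M | 4 mM | 12 mM | run made earlier |  |
| flask | 2.0 M | 1.00 M | 4.0 mM | 7.7 mM |  | 4.0 h |

eta run (percent of the starting material charged): time / min: target / % = 4.00: 9; 12.0: 21; 20.0: 25; 30.0: 26; 40.0: 27; 60.0: 27; 80.0: 25

(readings scatter by 2 percentage points)

* the moment within 4.0 h at which there is most target
* the amount of target, in percent of the starting material charged, at that time
* earliest time at which at least nineteen twentieths of that best amount are there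
* latest time at which they still are

- what was read earlier has a scatter of 2 percentage points, one standard deviation
- no earlier run changes the charge of added ligand; that part of a forecast is a guess

1. In the eta run, target reads 27 % at 40.0 min. That is below the 50.0 % allowed by the partner, the limiting reagent if the two react one to one.
2. We work with the fraction left after the top. In the eta run, 92.6 % of the top reading stands at 80.0 min. This gives a loss constant k, the minus logarithm of the fraction left per unit time, of 0.00192 /min. It is rough: the fall is 2 percentage points against a scatter of 2 points.
3. Our guess is that the loss needs free catalyst and that ligand binds catalyst tightly, one to one. Free catalyst then goes as 1/s, where s is the spare ligand, the added ligand charged beyond the catalyst.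
4. Our flask has s = 3.70 mM, and the eta run has 8.00 mM. So we expect k to be about twice as large in our flask: 0.00416 /min.
5. Losing 5 % from the top then takes about 12.0 min. Counted from the top reading of the eta run, our estimate of shut is 0.867 h.

The forecast gives 0.7 h, 27 %, 0.37 h and 1.4 h, in its words: “Its direction is unknown, so I keep the eta numbers as the central guess”. Our estimate of shut is earlier.

The flask gives 0.659 h, 26.7 %, 0.399 h and 1.10 h.

    starting material + partner ⇌ isomer of the product (K = 69.0 /M, k = 0.0120 /M/min)
    starting material + partner ⇌ target (K = 2.90 /M, k = 0.0330 /M/min)
    catalyst + target → catalyst + over-reaction product (k = 2.50 /M/min)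
    target + catalyst ⇌ isomer of the product + catalyst, rate k4*[catalyst]*[target] forward; the back reaction follows from the equilibrium constant (k = 5.10 /M/min)
    catalyst + added ligand ⇌ idle complex, settled at all times (K = 5700 /M)

The forecast and the flask part on shut, where 1.10 h stands below 1.4 h. At the best time, our flask holds 3.87 mM of free added ligand against s = 3.70 mM, with 4.33 % of the catalyst free. The neighbouring flask, charged with 0.0031 M of added ligand and otherwise like ours, has s = −0.900 mM, which leaves 22.5 % of the catalyst unpaired by our count. It holds 31.9 % free at 4.00 h. Of its best of 22.4 %, 16.4 % is left then, against 51.8 % in our flask.

Readings and results were computed with made-up constants; the scatter is artificial.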